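## Structural features

The target is a germacranolide: a ten-membered carbocycle (C1–C10, methyl C15 on C4, methyl C14 on C10) fused across C6–C7 to an α-methylene-γ-butyrolactone (oxygen on C6, C11=C13, C12 carbonyl) with a trans ring fusion. The ring also carries a trans 1,10-epoxide, a cis 4,5-epoxide, a free 2α-hydroxyl and an 8α-angelate; α is the face of H7 and of the C2, C6 and C8 oxygens, β is the face of C11. The eight stereocentres (1R,2S,4R,5S,6S,7R,8S,10R) form two contiguous sets, C10–C1–C2 and C4–C5–C6–C7–C8, linked only by the C3 and C9 methylenes. Fragile groups are the angelate (Z to E isomerisation to the tiglate under base or nucleophilic catalysis), the α-methylene lactone (Michael acceptor), both epoxides (acid, transannular opening) and, before epoxidation, the allylic C6–O bond and the 1,5-diene (Cope rearrangement on heating). The real difficulty is the medium ring itself, with one E and one Z trisubstituted alkene, and the relay of configuration across a conformationally mobile ring (C8 relative to C2, then C7 and C6). The key step exploits the fact that the C6 oxygen, the E C1=C10 unit and the cis C4=C5 unit are the pattern of a cyclodeca-2,6-dienone that a cyclohex-2-enol (ring atoms C1–C6) delivers by ring expansion when C1 carries an isopropenyl group (C10, C9, C14) and the carbinol carbon C6 carries a vinyl group (C7, C8) whose terminus bears silicon as the masked C8 hydroxyl. Two points of the design are corrected here: the cyclohexenol is a 2-isopropenyl-1-vinylcyclohex-2-enol (the silylvinyl group sits on the carbinol carbon), and the C2 oxygen is carried as a 4-methoxybenzyl ether, because a silyl ether at C2 would not survive the fluoride needed to unmask C8.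

## Logic of the disconnections

47 ⇒ 44 + 45. Both epoxides are cut (C1–O/C10–O and C4–O/C5–O). The C2 hydroxyl is allylic to C1=C10 and homoallylic to C4=C5, so one directing group can deliver both oxygens. Two rings and four stereocentres disappear. The forward step must transfer oxygen syn to the metal-bound hydroxyl on both alkenes and leave the two electron-poor alkenes alone; placing it last means no base or acid touches the epoxides.

44 ⇒ 43. The O–CH2Ar bond at C2 is cut (protecting group). The ether must survive fluoride, strong base and acylation and come off oxidatively without touching the angelate.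

43 ⇒ 40 + 41. The C8 O–acyl bond is cut. Acylation is placed after the methylenation so that no strong base meets the isomerisable angelate. The forward step must not isomerise Z to E.

40 ⇒ 35 + 36. The C11=C13 bond is cut. The exocyclic alkene is installed while only robust groups are present. The forward step needs a lactone enolate beside a free C8 alkoxide.

35 ⇒ 32 + 33. The C8–O bond is traced back to a C8–Si bond. An oxygen at C8 would be a β-alkoxy ketone at the stage of 25 and 28, whereas silicon is inert there. The forward oxidation must go with retention and leave the C2 ether and the lactone intact.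

32 ⇒ 31. The lactone alkyl C6–O bond is cut, to be formed with inversion. Outer-face hydride delivery is expected to give the 6β alcohol, so the trans fusion is planned through intramolecular SN2 closure. The forward step needs backside attack at an allylic carbinol without ionisation.

31 ⇒ 28 + 29. The C6–H bond (ketone reduction) and the ester are cut. The stereocentre at C6 is removed. The forward step needs 1,2-reduction of the enone.

28 ⇒ 25 + 26. The C7–C11 bond is cut. This removes the side chain and the C7 stereocentre. The forward alkylation must be regioselective for C7 and occur anti to the C8 silyl group.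

25 ⇒ 22. Retro-[3,3]: C1–C6 is reconnected and C8–C9 is cut. The ten-membered ring, the E alkene and the C8 stereocentre are traded for a cyclohexenol whose three stereocentres are set by ordinary six-ring chemistry. The forward step needs a chair transition state of the right sense, which requires the two alkenyl groups trans and the vinylsilane E.

22 ⇒ 15 + 19. The C6–C7 bond is cut (carbonyl addition). The alkenyl nucleophile carries the E geometry and the silicon; it must add anti to the isopropenyl group without enolising the ketone.

19 ⇒ 16 + 17. The Si–C bond is cut. Both partners are commercial and the E geometry comes from 16.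

15 ⇒ 11 + 12. The C1–C10 bond is cut. The forward alkenylation must occur at the α′ carbon, trans to the neighbouring ether, without later epimerisation or conjugation.

11 ⇒ 9 ⇒ 7 + 8 (with 10). The C4–C15 bond is cut and the carbonyl is transposed 1,3. This turns a simple 5-alkoxycyclohexenone into the 3-methyl enone with the carbonyl next to the future C1.

7 ⇒ 5 ⇒ 3 ⇒ 1 + 2 (with 4). The enone is traced to a meso diol: the β C–O bond (acetate) is cut, the carbinol is oxidised, and the two enantiotopic hydroxyls are told apart by an enzyme. One cheap achiral triol supplies all six ring carbons and the C2 oxygen.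

## Other disconnections considered

Alternative 1: The cut is C7–C11, made last, so that the lactone is annulated onto a finished ten-membered diepoxide. In the forward sense the C6 diazophosphonoacetate A2 is decomposed by Rh2(OAc)4 and the metal carbene inserts into a C7–H bond (1,5-insertion) to give the α-phosphono lactone A1. A Horner–Wadsworth–Emmons reaction of A1 with formaldehyde and desilylation at C2 would finish the target.
- In its favour: insertion is stereoretentive at C7 and five-membered ring formation is preferred. The phosphonate turns the α-methylenation into a mild carbonate-base olefination at the very end; on this point the alternative is better than the chosen plan, which needs a lithium amide (though before the angelate is present).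
- Against it here: the C7 hydrogens are deactivated by the adjacent C8 acyloxy group. The epoxide oxygens can trap the electrophilic carbene as oxonium ylides, and C5–H is a competing 1,5-site. Which C7 hydrogen reacts (trans or cis fusion) rests on ring conformation alone.
- Comparison: the step builds one ring, one skeletal bond and one stereocentre, equal to the oxy-Cope step in count. It leaves the whole medium-ring problem (ring, both alkene geometries, C8 relative to C2, both epoxides) to earlier chemistry that the chosen step solves. Mechanistically it depends on site selection among several C–H bonds and Lewis-basic traps, whereas the sigmatropic shift has one favourable chair. It would save about two steps at the end but needs a precursor at least as long as the route to 44.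

Alternative 2: The cut is C2–C3 together with O–C4: the ten-membered ring is closed end to end by an intramolecular nitrile oxide–alkene cycloaddition. Oxidation of the aldoxime A4 with NaOCl triggers 1,3-dipolar addition onto the 1,1-disubstituted C3=C4 alkene and would give the isoxazoline-bridged lactone A3. N–O cleavage, C2 ketone reduction, closure of the 4,5-epoxide from the C4 oxygen onto activated C5, exchange of the C8 silyl ether for the angelate, 1,10-epoxidation and methylenation would follow.
- In its favour: the step forms two bonds, two rings and the C4 stereocentre at once, more construction per step than the chosen key step (better on this point). The regiochemistry (oxygen to the substituted carbon) is reliable. The C6–C7–C8 triad is set on a five-membered lactone and not on a flexible medium ring (also better).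
- Against it here: end-to-end closure of a ten-membered ring fights strain and entropy, so dimerisation of the dipole competes and high dilution is needed. The C4 configuration depends on chain folding. Afterwards the C2 oxygen must be unveiled as a β-hydroxy ketone (retro-aldol risk) and reduced to 2α, and the C1=C10 alkene, conjugated to C2 at that stage, must be epoxidised on the right face.
- Comparison: the oxy-Cope step makes the ring by expansion, without the entropic penalty, and carries C2 and both alkene geometries into the ring unchanged. The alternative needs roughly six to eight operations after its key step, so it is no shorter and probably longer.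

Alternative 3: The cut is the lactone C6–O bond together with C5–I: the ten-membered 4-hydroxy-5Z-ene acid A6 is iodolactonised. Iodine activates C5=C6, the C12 carboxylate attacks C6 (5-exo) anti to iodine to give the iodo lactone A5, and base then lets the C4 alkoxide displace iodide with inversion at C5 to form the cis 4,5-epoxide.
- In its favour: anti addition ties C5 to C6 and the epoxide follows stereospecifically. Two of the least secure relationships of the chosen plan (C6 by reduction and inversion, the 4,5-epoxide by remote direction) are replaced by one stereospecific event; here the alternative is better. The conditions are equally mild, and the step sets two stereocentres.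
- Against it here: it presupposes a ten-membered ring that already holds the E C1=C10 alkene, a Z C5=C6 alkene, the C4 tertiary carbinol and C2, C7 and C8, so the medium-ring problem is untouched. The trisubstituted C1=C10 alkene is the more nucleophilic one and invites iodonium formation and transannular pathways. The free C4 hydroxyl is a competing nucleophile. The face of iodonium formation, and with it the trans fusion, depends on ring conformation (reversibility may help).
- Comparison: it builds one five-membered ring and no carbocycle. Afterwards the C8 ether must still be exchanged for the angelate, C2 deprotected, C1=C10 epoxidised and C11 methylenated, so the end game is as long as the chosen one.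

Key step: step 9

Assumption: the lipase of step 2 is taken to acylate the R-configured carbinol flanked by the ether-bearing arm (Kazlauskas rule), giving 5; germacranolide numbering and the α/β labels defined above are used for all ring compounds from 22 on.

## Route

Step 1
Reactants: 1 cis,cis-cyclohexane-1,3,5-triol; 2 4-methoxybenzyl chloride
Product: 3 cis,cis-5-[(4-methoxybenzyl)oxy]cyclohexane-1,3-diol (meso)
Conditions: NaH (1.0 equiv), 1 (3 equiv), DMF, 0 °C; then 2 (1.0 equiv), Bu4NI (cat.), 0 °C to rt
Reagents that add atoms: 4-methoxybenzyl chloride, COc1ccc(CCl)cc1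
Why: Williamson etherification; the three hydroxyls of 1 are equivalent, so only the degree of alkylation has to be controlled, which the excess of triol does, and the mono-ether keeps a mirror plane so no stereocentre is set.

Step 2
Reactants: 3 cis,cis-5-[(4-methoxybenzyl)oxy]cyclohexane-1,3-diol; 4 vinyl acetate
Product: 5 (1R,3R,5S)-3-hydroxy-5-[(4-methoxybenzyl)oxy]cyclohexyl acetate
Conditions: immobilised Candida antarctica lipase B, vinyl acetate (5 equiv), t-BuOMe, 30 °C
Reagents that add atoms: vinyl acetate, C=COC(C)=O
Why: Lipase-catalysed desymmetrisation of a meso 1,3-diol by irreversible transesterification; the enzyme distinguishes the enantiotopic carbinols and so fixes the absolute configuration of the ether carbon that becomes C2.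

Step 3
Reactants: 5 (1R,3R,5S)-3-hydroxy-5-[(4-methoxybenzyl)oxy]cyclohexyl acetate
Product: 7 (R)-5-[(4-methoxybenzyl)oxy]cyclohex-2-en-1-one, via β-acetoxy ketone 6 (not isolated)
Conditions: Dess–Martin periodinane, CH2Cl2, 0 °C to rt; then Et3N, 0 °C to rt
Reagents that add atoms: none
Why: Dess–Martin oxidation gives a β-acetoxy ketone that loses acetic acid by E1cB elimination under mild amine base; acetate is a far better leaving group than the benzylic alkoxide, so the alkene forms on the acetate side and the ether stereocentre is untouched.

Step 4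
Reactants: 7 (R)-5-[(4-methoxybenzyl)oxy]cyclohex-2-en-1-one; 8 methyllithium
Product: 9 (5R)-5-[(4-methoxybenzyl)oxy]-1-methylcyclohex-2-en-1-ol (both C1 epimers)
Conditions: MeLi, Et2O, −78 °C; then H2O
Reagents that add atoms: methyllithium, [Li]C
Why: 1,2-addition of a hard organolithium to the enone carbonyl at low temperature; the new carbinol centre is destroyed in the next step, so its configuration does not matter.

Step 5
Reactants: 9 (5R)-5-[(4-methoxybenzyl)oxy]-1-methylcyclohex-2-en-1-ol; 10 pyridinium chlorochromate
Product: 11 (S)-5-[(4-methoxybenzyl)oxy]-3-methylcyclohex-2-en-1-one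
Conditions: C5H5NH[CrO3Cl] (2 equiv), 4 Å molecular sieves, CH2Cl2, rt
Reagents that add atoms: pyridinium chlorochromate, [O-][Cr](=O)(=O)Cl.c1cc[nH+]cc1
Why: Babler–Dauben oxidative transposition: the tertiary allylic chromate ester undergoes a [3,3] shift and the resulting secondary chromate is oxidised, which moves the carbonyl to the carbon that becomes C6 and leaves the methyl on the alkene carbon that becomes C4.

Step 6
Reactants: 11 (S)-5-[(4-methoxybenzyl)oxy]-3-methylcyclohex-2-en-1-one; 12 2-bromopropene
Product: 15 (5S,6R)-5-[(4-methoxybenzyl)oxy]-3-methyl-6-(prop-1-en-2-yl)cyclohex-2-en-1-one, via lithium enolate 13 (not isolated), via chlorozinc enolate 14 (not isolated)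
Conditions: LiN(i-Pr)2 (1.05 equiv), THF, −78 °C; ZnCl2 (1.1 equiv), −78 to 0 °C; then 12 (1.5 equiv), Pd[P(t-Bu)3]2 (5 mol %), 0 °C to rt
Reagents that add atoms: 2-bromopropene, CC(Br)=C
Why: Kinetic deprotonation gives the cross-conjugated α′ enolate, and palladium-catalysed α-alkenylation of its zinc enolate (Negishi-type enolate coupling: oxidative addition of 12 to zerovalent palladium, transmetallation, reductive elimination) forms C1–C10 on the face anti to the neighbouring ether, giving the trans isomer. The weakly basic zinc enolate should not deprotonate the more acidic product, so the configuration set in the bond-forming event is kept and the β,γ-alkene is not drawn into conjugation.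

Step 7
Reactants: 16 (E)-1,2-bis(tributylstannyl)ethene; 17 benzylchlorodimethylsilane
Product: 19 (E)-benzyl(dimethyl)[2-(tributylstannyl)ethenyl]silane, via (E)-2-(tributylstannyl)ethenyllithium 18 (not isolated)
Conditions: n-BuLi (1.0 equiv), THF, −78 °C; then 17, −78 °C to rt
Reagents that add atoms: (E)-1,2-bis(tributylstannyl)ethene, CCCC[Sn](CCCC)(CCCC)/C=C/[Sn](CCCC)(CCCC)CCCC; benzylchlorodimethylsilane, C[Si](C)(Cl)Cc1ccccc1
Why: Tin–lithium exchange on one stannyl group gives a configurationally stable E alkenyllithium, which is silylated with retention of the alkene geometry.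

Step 8
Reactants: 15 (5S,6R)-5-[(4-methoxybenzyl)oxy]-3-methyl-6-(prop-1-en-2-yl)cyclohex-2-en-1-one; 19 (E)-benzyl(dimethyl)[2-(tributylstannyl)ethenyl]silane
Product: 22 (1S,5S,6R)-1-{(E)-2-[benzyl(dimethyl)silyl]ethenyl}-5-[(4-methoxybenzyl)oxy]-3-methyl-6-(prop-1-en-2-yl)cyclohex-2-en-1-ol, via silylethenyllithium 20 (not isolated), via dichlorocerium reagent 21 (not isolated)
Conditions: 19 (1.3 equiv), n-BuLi, THF, −78 °C; CeCl3 (anhydrous), −78 °C; then 15, −78 °C; then H2O
Reagents that add atoms: none
Why: A second tin–lithium exchange and transmetallation to cerium give a weakly basic alkenyl nucleophile that adds 1,2 to the enone without enolising the doubly activated C1–H. Alkenyl nucleophiles attack 6-substituted cyclohexenones anti to the adjacent substituent, which sets the tertiary carbinol with the two alkenyl groups trans, and the E vinylsilane is delivered intact.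

Step 9
Reactants: 22 (1S,5S,6R)-1-{(E)-2-[benzyl(dimethyl)silyl]ethenyl}-5-[(4-methoxybenzyl)oxy]-3-methyl-6-(prop-1-en-2-yl)cyclohex-2-en-1-ol
Product: 25 (2Z,5S,6E,9S)-9-[benzyl(dimethyl)silyl]-5-[(4-methoxybenzyl)oxy]-3,7-dimethylcyclodeca-2,6-dien-1-one, via potassium alkoxide 23 (not isolated), via potassium enolate 24 (not isolated)
Conditions: KH (1.5 equiv), 18-crown-6 (1.5 equiv), THF, 0 °C to rt; then inverse quench into H2O/THF, −78 °C
Reagents that add atoms: none
Why: Anionic oxy-Cope rearrangement, the alkoxide-accelerated [3,3] sigmatropic shift of the 3-oxido-1,5-diene C8=C7–C6(O−)–C1–C10=C9, a reaction type well established for 1,2-dialkenylcyclohexanols. The ten-membered ring arises by ring expansion through a six-membered chair transition state, not by end-to-end cyclisation: C1–C6 breaks as C8–C9 forms, and C2–C5 of the cyclohexene become the bridge between the new termini. Because the alkenyl groups are trans, both ring bonds (C6–C5 and C1–C2) are equatorial on the chair, which turns C1=C10 out E, while the cis C4=C5 bond is carried over unchanged. The only new stereocentre, C8, is controlled by the E geometry of the vinylsilane (silicon equatorial) and by the sense of the chair, which the C1 and C6 configurations fix; this gives 8S, with silicon on the face of the C2 oxygen. The step needs chair over boat and [3,3] over [1,3] shift or fragmentation: the trans-diequatorial substrate has one strain-free chair, the second 1,5-diene through the ring alkene would require the isopropenyl group to reach across the ring, and the C2 ether is 1,3-trans to the alkoxide and too poor a leaving group for Grob fragmentation. The regiodefined C6–C7 enolate is protonated cold by inverse quench so that it cannot equilibrate to the extended dienolate.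

Step 10
Reactants: 25 (2Z,5S,6E,9S)-9-[benzyl(dimethyl)silyl]-5-[(4-methoxybenzyl)oxy]-3,7-dimethylcyclodeca-2,6-dien-1-one; 26 ethyl iodoacetate
Product: 28 ethyl 2-[(1S,3Z,6S,7E,10S)-10-[benzyl(dimethyl)silyl]-6-[(4-methoxybenzyl)oxy]-4,8-dimethyl-2-oxocyclodeca-3,7-dien-1-yl]acetate, via lithium enolate 27 (not isolated)
Conditions: LiN(i-Pr)2 (1.1 equiv), THF, −78 °C; then 26, DMPU, −78 to −40 °C
Reagents that add atoms: ethyl iodoacetate, CCOC(=O)CI
Why: Kinetic deprotonation of the enone at the α′ carbon C7 regenerates the cross-conjugated enolate, which is alkylated by the reactive iodoacetate. Attack from the outer face of the ring, anti to the transannular C1=C10 unit, places the new chain equatorial and trans to the neighbouring C8 silyl group, the 7β configuration of the target.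

Step 11
Reactants: 28 ethyl 2-[(1S,3Z,6S,7E,10S)-10-[benzyl(dimethyl)silyl]-6-[(4-methoxybenzyl)oxy]-4,8-dimethyl-2-oxocyclodeca-3,7-dien-1-yl]acetate; 29 lithium hydroxide
Product: 31 (1(10)E,4Z)-8α-[benzyl(dimethyl)silyl]-6β-hydroxy-2α-[(4-methoxybenzyl)oxy]-13-norgermacra-1(10),4-dien-12-oic acid, via hydroxy ester 30 (not isolated)
Conditions: NaBH4, CeCl3·7H2O, MeOH, −78 to −20 °C; then LiOH, THF/H2O, 0 °C to rt; HCl (1 M) to pH 5, 0 °C
Reagents that add atoms: lithium hydroxide, [Li+].[OH-]
Why: Luche 1,2-reduction of the enone carbonyl followed by ester saponification. Hydride should enter from the outer face, the same side of the former enolate plane as the C7 substituent; because C5 and C8 are transoid across C6–C7 this gives the 6β alcohol, with hydroxyl and side chain close to anti-periplanar so that closure with retention is disfavoured. Should hydride add to the other face instead, acid-catalysed closure would lead to 32 without inversion.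

Step 12
Reactants: 31 (1(10)E,4Z)-8α-[benzyl(dimethyl)silyl]-6β-hydroxy-2α-[(4-methoxybenzyl)oxy]-13-norgermacra-1(10),4-dien-12-oic acid
Product: 32 (1(10)E,4Z)-8α-[benzyl(dimethyl)silyl]-2α-[(4-methoxybenzyl)oxy]-13-norgermacra-1(10),4-dien-12,6α-olide
Conditions: PPh3, i-PrO2CN=NCO2i-Pr, THF, 0 °C
Reagents that add atoms: none
Why: Mitsunobu lactonisation: the C6 hydroxyl is activated as an alkoxyphosphonium ion and displaced by the carboxylate (5-exo-tet, SN2) with inversion, which puts the lactone oxygen α and trans to C7–C11. The anti arrangement of leaving group and side chain in the ring favours this backside closure.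

Step 13
Reactants: 32 (1(10)E,4Z)-8α-[benzyl(dimethyl)silyl]-2α-[(4-methoxybenzyl)oxy]-13-norgermacra-1(10),4-dien-12,6α-olide; 33 hydrogen peroxide
Product: 35 (1(10)E,4Z)-8α-hydroxy-2α-[(4-methoxybenzyl)oxy]-13-norgermacra-1(10),4-dien-12,6α-olide, via fluorosilane 34 (not isolated)
Conditions: Bu4NF (2 equiv), THF, 0 °C to rt; then H2O2 (30 %), KHCO3, MeOH, rt
Reagents that add atoms: hydrogen peroxide, OO
Why: Tamao–Fleming oxidation: fluoride cleaves the benzyl–silicon bond to a fluorosilane, which peroxide oxidises by 1,2-migration of C8 from silicon to oxygen with retention, giving the 8S alcohol. The 4-methoxybenzyl ether is inert to fluoride, and the bicarbonate buffer keeps the alkoxide concentration too low for lactone migration to O8.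

Step 14
Reactants: 35 (1(10)E,4Z)-8α-hydroxy-2α-[(4-methoxybenzyl)oxy]-13-norgermacra-1(10),4-dien-12,6α-olide; 36 dimethyl(methylene)ammonium iodide
Product: 40 (1(10)E,4Z)-8α-hydroxy-2α-[(4-methoxybenzyl)oxy]germacra-1(10),4,11(13)-trien-12,6α-olide, via dilithium enolate alkoxide 37 (not isolated), via Mannich base 38 (not isolated), via methiodide 39 (not isolated)
Conditions: LiN(i-Pr)2 (2.3 equiv), THF, −78 °C; then 36 (3 equiv), −78 °C to rt, H2O; then MeI, MeOH, rt; then NaHCO3, CH2Cl2/H2O, rt
Reagents that add atoms: dimethyl(methylene)ammonium iodide, C=[N+](C)C.[I-]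
Why: Eschenmoser methylenation: the lactone enolate, formed beside the C8 alkoxide, undergoes a Mannich reaction with the iminium salt, and quaternisation followed by mild-base elimination of trimethylamine gives the exocyclic alkene. The strong base is used here, before the angelate and the epoxides exist.

Step 15
Reactants: 40 (1(10)E,4Z)-8α-hydroxy-2α-[(4-methoxybenzyl)oxy]germacra-1(10),4,11(13)-trien-12,6α-olide; 41 angelic acid
Product: 43 (1(10)E,4Z)-8α-angeloyloxy-2α-[(4-methoxybenzyl)oxy]germacra-1(10),4,11(13)-trien-12,6α-olide, via mixed anhydride 42 (not isolated)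
Conditions: 41 (3 equiv), 2,4,6-Cl3C6H2COCl, Et3N, toluene, rt; then 40, toluene, 60 °C
Reagents that add atoms: angelic acid, C/C=C(/C)C(=O)O
Why: Yamaguchi-type esterification through the mixed anhydride without a nucleophilic catalyst, the conditions under which angelates are formed without Z to E isomerisation to the tiglate; only the C8 hydroxyl is free, and the moderate temperature avoids Cope rearrangement of the 1,5-diene.

Step 16
Reactants: 43 (1(10)E,4Z)-8α-angeloyloxy-2α-[(4-methoxybenzyl)oxy]germacra-1(10),4,11(13)-trien-12,6α-olide
Product: 44 (1(10)E,4Z)-8α-angeloyloxy-2α-hydroxygermacra-1(10),4,11(13)-trien-12,6α-olide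
Conditions: DDQ (1.5 equiv), CH2Cl2/pH 7 buffer, 0 °C to rt
Reagents that add atoms: none
Why: Oxidative cleavage of the 4-methoxybenzyl ether (hydride abstraction from the electron-rich benzylic position, then hydrolysis of the oxocarbenium ion); the ester, the α-methylene lactone and the alkenes are inert to the quinone.

Step 17
Reactants: 44 (1(10)E,4Z)-8α-angeloyloxy-2α-hydroxygermacra-1(10),4,11(13)-trien-12,6α-olide; 45 tert-butyl hydroperoxide
Product: 47 (1R,2S,4R,5S,6S,7R,8S,10R)-8α-angeloyloxy-1β,10α:4α,5α-diepoxy-2α-hydroxygermacr-11(13)-en-12,6α-olide (CNP0388761.2), via 1,10-epoxide 46 (not isolated)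
Conditions: VO(acac)2 (10 mol %), t-BuOOH (3 equiv, anhydrous, in decane), CH2Cl2, 0 °C to rt
Reagents that add atoms: tert-butyl hydroperoxide, CC(C)(C)OO
Why: Hydroxyl-directed epoxidation by the vanadium alkyl peroxide bound to the C2 oxygen. For the allylic C1=C10 bond, allylic 1,3-strain with the cis C14 methyl places H2 in the alkene plane and delivers oxygen to the hydroxyl-bearing outer face (threo epoxy alcohol, 1R,10R); the homoallylic cis C4=C5 bond is then epoxidised on the face of the vanadate (4R,5S). The electron-poor C11=C13 and angelate alkenes do not react.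

## Compound list

1 | cis,cis-cyclohexane-1,3,5-triol | O[C@@H]1C[C@H](O)C[C@H](O)C1 | starting material
2 | 4-methoxybenzyl chloride | COc1ccc(CCl)cc1 | starting material
3 | cis,cis-5-[(4-methoxybenzyl)oxy]cyclohexane-1,3-diol (meso) | O[C@H]1C[C@@H](O)C[C@@H](OCc2ccc(OC)cc2)C1 | intermediate
4 | vinyl acetate | C=COC(C)=O | starting material
5 | (1R,3R,5S)-3-hydroxy-5-[(4-methoxybenzyl)oxy]cyclohexyl acetate (all-cis) | O[C@H]1C[C@@H](OC(C)=O)C[C@@H](OCc2ccc(OC)cc2)C1 | intermediate
6 | (1S,3R)-3-[(4-methoxybenzyl)oxy]-5-oxocyclohexyl acetate (cis) | O=C1C[C@@H](OC(C)=O)C[C@@H](OCc2ccc(OC)cc2)C1 | intermediate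
7 | (R)-5-[(4-methoxybenzyl)oxy]cyclohex-2-en-1-one | O=C1C=CC[C@@H](OCc2ccc(OC)cc2)C1 | intermediate
8 | methyllithium | [Li]C | starting material
9 | (5R)-5-[(4-methoxybenzyl)oxy]-1-methylcyclohex-2-en-1-ol (both C1 epimers) | CC1(O)C=CC[C@@H](OCc2ccc(OC)cc2)C1 | intermediate
10 | pyridinium chlorochromate | [O-][Cr](=O)(=O)Cl.c1cc[nH+]cc1 | starting material
11 | (S)-5-[(4-methoxybenzyl)oxy]-3-methylcyclohex-2-en-1-one | O=C1C=C(C)C[C@H](OCc2ccc(OC)cc2)C1 | intermediate
12 | 2-bromopropene | CC(Br)=C | starting material
13 | lithium enolate of 11 (cross-conjugated α′ enolate) | [Li]OC1=C[C@@H](OCc2ccc(OC)cc2)CC(C)=C1 | intermediate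
14 | chlorozinc enolate of 11 | Cl[Zn]OC1=C[C@@H](OCc2ccc(OC)cc2)CC(C)=C1 | intermediate
15 | (5S,6R)-5-[(4-methoxybenzyl)oxy]-3-methyl-6-(prop-1-en-2-yl)cyclohex-2-en-1-one (trans) | O=C1C=C(C)C[C@H](OCc2ccc(OC)cc2)[C@H]1C(C)=C | intermediate
16 | (E)-1,2-bis(tributylstannyl)ethene | CCCC[Sn](CCCC)(CCCC)/C=C/[Sn](CCCC)(CCCC)CCCC | starting material
17 | benzylchlorodimethylsilane | C[Si](C)(Cl)Cc1ccccc1 | starting material
18 | (E)-2-(tributylstannyl)ethenyllithium | [Li]/C=C/[Sn](CCCC)(CCCC)CCCC | intermediate
19 | (E)-benzyl(dimethyl)[2-(tributylstannyl)ethenyl]silane | CCCC[Sn](CCCC)(CCCC)/C=C/[Si](C)(C)Cc1ccccc1 | intermediate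
20 | (E)-2-[benzyl(dimethyl)silyl]ethenyllithium | [Li]/C=C/[Si](C)(C)Cc1ccccc1 | intermediate
21 | (E)-{2-[benzyl(dimethyl)silyl]ethenyl}cerium dichloride | Cl[Ce](Cl)/C=C/[Si](C)(C)Cc1ccccc1 | intermediate
22 | (1S,5S,6R)-1-{(E)-2-[benzyl(dimethyl)silyl]ethenyl}-5-[(4-methoxybenzyl)oxy]-3-methyl-6-(prop-1-en-2-yl)cyclohex-2-en-1-ol | O[C@@]1(/C=C/[Si](C)(C)Cc2ccccc2)C=C(C)C[C@H](OCc2ccc(OC)cc2)[C@H]1C(C)=C | intermediate
23 | potassium alkoxide of 22 | [K]O[C@@]1(/C=C/[Si](C)(C)Cc2ccccc2)C=C(C)C[C@H](OCc2ccc(OC)cc2)[C@H]1C(C)=C | intermediate
24 | potassium C6–C7 enolate of 25 (C5 and C8 trans across the enolate) | [K]O/C1=C\[C@@H]([Si](C)(C)Cc2ccccc2)C/C(C)=C/[C@@H](OCc2ccc(OC)cc2)C/C(C)=C\1 | intermediate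
25 | (2Z,5S,6E,9S)-9-[benzyl(dimethyl)silyl]-5-[(4-methoxybenzyl)oxy]-3,7-dimethylcyclodeca-2,6-dien-1-one | O=C1C[C@@H]([Si](C)(C)Cc2ccccc2)C/C(C)=C/[C@@H](OCc2ccc(OC)cc2)C/C(C)=C\1 | intermediate
26 | ethyl iodoacetate | CCOC(=O)CI | starting material
27 | lithium C6–C7 enolate of 25 | [Li]OC1=C[C@@H]([Si](C)(C)Cc2ccccc2)C/C(C)=C/[C@@H](OCc2ccc(OC)cc2)C/C(C)=C\1 | intermediate
28 | ethyl 2-[(1S,3Z,6S,7E,10S)-10-[benzyl(dimethyl)silyl]-6-[(4-methoxybenzyl)oxy]-4,8-dimethyl-2-oxocyclodeca-3,7-dien-1-yl]acetate | O=C1[C@H](CC(=O)OCC)[C@@H]([Si](C)(C)Cc2ccccc2)C/C(C)=C/[C@@H](OCc2ccc(OC)cc2)C/C(C)=C\1 | intermediate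
29 | lithium hydroxide | [Li+].[OH-] | starting material
30 | ethyl (1(10)E,4Z)-8α-[benzyl(dimethyl)silyl]-6β-hydroxy-2α-[(4-methoxybenzyl)oxy]-13-norgermacra-1(10),4-dien-12-oate | O[C@@H]1[C@H](CC(=O)OCC)[C@@H]([Si](C)(C)Cc2ccccc2)C/C(C)=C/[C@@H](OCc2ccc(OC)cc2)C/C(C)=C\1 | intermediate
31 | (1(10)E,4Z)-8α-[benzyl(dimethyl)silyl]-6β-hydroxy-2α-[(4-methoxybenzyl)oxy]-13-norgermacra-1(10),4-dien-12-oic acid | O[C@@H]1[C@H](CC(=O)O)[C@@H]([Si](C)(C)Cc2ccccc2)C/C(C)=C/[C@@H](OCc2ccc(OC)cc2)C/C(C)=C\1 | intermediate
32 | (1(10)E,4Z)-8α-[benzyl(dimethyl)silyl]-2α-[(4-methoxybenzyl)oxy]-13-norgermacra-1(10),4-dien-12,6α-olide (trans-fused) | C1C(=O)O[C@H]2[C@H]1[C@@H]([Si](C)(C)Cc3ccccc3)C/C(C)=C/[C@@H](OCc3ccc(OC)cc3)C/C(C)=C\2 | intermediate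
33 | hydrogen peroxide | OO | starting material
34 | 8α-[fluoro(dimethyl)silyl] analogue of 32 | C1C(=O)O[C@H]2[C@H]1[C@@H]([Si](C)(C)F)C/C(C)=C/[C@@H](OCc3ccc(OC)cc3)C/C(C)=C\2 | intermediate
35 | (1(10)E,4Z)-8α-hydroxy-2α-[(4-methoxybenzyl)oxy]-13-norgermacra-1(10),4-dien-12,6α-olide | C1C(=O)O[C@H]2[C@H]1[C@@H](O)C/C(C)=C/[C@@H](OCc3ccc(OC)cc3)C/C(C)=C\2 | intermediate
36 | dimethyl(methylene)ammonium iodide | C=[N+](C)C.[I-] | starting material
37 | dilithium salt of 35 (C8 alkoxide, C11–C12 lactone enolate) | C1=C(O[Li])O[C@H]2[C@H]1[C@@H](O[Li])C/C(C)=C/[C@@H](OCc3ccc(OC)cc3)C/C(C)=C\2 | intermediate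
38 | 11-[(dimethylamino)methyl] derivative of 35 (either C11 epimer) | CN(C)CC1C(=O)O[C@H]2[C@H]1[C@@H](O)C/C(C)=C/[C@@H](OCc3ccc(OC)cc3)C/C(C)=C\2 | intermediate
39 | trimethylammonium iodide of 38 | C[N+](C)(C)CC1C(=O)O[C@H]2[C@H]1[C@@H](O)C/C(C)=C/[C@@H](OCc3ccc(OC)cc3)C/C(C)=C\2.[I-] | intermediate
40 | (1(10)E,4Z)-8α-hydroxy-2α-[(4-methoxybenzyl)oxy]germacra-1(10),4,11(13)-trien-12,6α-olide | C=C1C(=O)O[C@H]2[C@H]1[C@@H](O)C/C(C)=C/[C@@H](OCc3ccc(OC)cc3)C/C(C)=C\2 | intermediate
41 | angelic acid, (Z)-2-methylbut-2-enoic acid | C/C=C(/C)C(=O)O | starting material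
42 | angelic 2,4,6-trichlorobenzoic anhydride | C/C=C(/C)C(=O)OC(=O)c1c(Cl)cc(Cl)cc1Cl | intermediate
43 | (1(10)E,4Z)-8α-angeloyloxy-2α-[(4-methoxybenzyl)oxy]germacra-1(10),4,11(13)-trien-12,6α-olide | C=C1C(=O)O[C@H]2[C@H]1[C@@H](OC(=O)/C(C)=C\C)C/C(C)=C/[C@@H](OCc3ccc(OC)cc3)C/C(C)=C\2 | intermediate
44 | (1(10)E,4Z)-8α-angeloyloxy-2α-hydroxygermacra-1(10),4,11(13)-trien-12,6α-olide | C=C1C(=O)O[C@H]2[C@H]1[C@@H](OC(=O)/C(C)=C\C)C/C(C)=C/[C@@H](O)C/C(C)=C\2 | intermediate
45 | tert-butyl hydroperoxide | CC(C)(C)OO | starting material
46 | (4Z)-8α-angeloyloxy-1β,10α-epoxy-2α-hydroxygermacra-4,11(13)-dien-12,6α-olide (1R,10R) | C=C1C(=O)O[C@H]2[C@H]1[C@@H](OC(=O)/C(C)=C\C)C[C@@]1(C)O[C@@H]1[C@@H](O)C/C(C)=C\2 | intermediate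
47 | (1R,2S,4R,5S,6S,7R,8S,10R)-8α-angeloyloxy-1β,10α:4α,5α-diepoxy-2α-hydroxygermacr-11(13)-en-12,6α-olide (CNP0388761.2) | C=C1C(=O)O[C@H]2[C@H]1[C@@H](OC(=O)/C(C)=C\C)C[C@@]1(C)O[C@@H]1[C@@H](O)C[C@@]1(C)O[C@@H]21 | target

## Step count and least certain steps

Total: 17 steps. Longest linear sequence: 16 steps (steps 1–6 and 8–17); step 7 is a one-step branch.

Step 9 (key step). The concerted shift may be slowed by the silyl substituent on the reacting alkene terminus, which would let stepwise cleavage and recombination of the alkoxide compete ([1,3] shift, fragmentation) or open a boat pathway, eroding ring size or the C8 configuration. Equilibration of the enolate on quench is a further risk. Fallback, setting out from 22 and returning at 25: the neutral thermal siloxy-Cope rearrangement. Silylation (Me3SiCl, imidazole, DMF) would give the trimethylsilyl ether F1. Brief heating in toluene at about 190 °C in a sealed tube would give the trimethylsilyl enol ether F2 through the same chair; the contact time is kept short because the product is itself a 1,5-diene. Mild hydrolysis (dilute HCl in THF at 0 °C) would release 25.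

Step 6. Proton transfer between the acidic product and unreacted enolate could erase the trans configuration or move the isopropenyl alkene into conjugation, and the C2 alkoxide could be lost by β-elimination on the way to a phenol. Fallback, setting out from 11 (through 13) and returning at 15: aldol addition of 13 to acetone at −78 °C would give the trans aldol adduct F3, with the new bond again formed anti to the ether. Dehydration towards a methyl group with SOCl2/pyridine at −20 °C would then give 15.

Step 10. Deprotonation could occur at the γ positions (C3 or C15) because the C7 hydrogens lie next to the bulky silyl group, and the electrophile could enter on the other enolate face or twice. Fallback, setting out from 22 and returning at 28: the deprotonation is avoided altogether by intercepting the regiodefined enolate 24 of the key step in the same flask, after exchange of potassium for lithium with LiBr at −78 °C, with 26; this makes no new compound (F0).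

Step 11. The C6 carbonyl can present either face in different ring conformers, so hydride delivery may be poorly face-selective. Fallback, setting out from 28 and returning at 32: the epimeric 6α-hydroxy acid F4 needs no inversion. It would be separated and closed with retention by acid catalysis (pyridinium 4-toluenesulfonate, CH2Cl2), so both epimers converge on 32.

Step 12. The hindered allylic carbinol may react through an acyloxyphosphonium ion (closure with retention) or by SN2′ attack at C4. Fallback, setting out from 25 and returning at 32: sulfonate displacement by a tert-butyl ester.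
- Alkylation of 27 with tert-butyl iodoacetate would give the keto tert-butyl ester F5.
- Luche reduction would give the 6β-hydroxy tert-butyl ester F6, which cannot lactonise spontaneously.
- Methanesulfonic anhydride and Et3N would give the mesylate F7, whose ester carbonyl displaces the sulfonate from the back with loss of 2-methylpropene to give 32.

Step 17. The second, homoallylic epoxidation may be incomplete or poorly face-selective because C4=C5 is remote from the hydroxyl and deactivated by the allylic lactone oxygen; over-oxidation of the carbinol is a lesser risk.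

## Further compounds

F1 | step 9 | trimethylsilyl ether of 22 | C[Si](C)(C)O[C@@]1(/C=C/[Si](C)(C)Cc2ccccc2)C=C(C)C[C@H](OCc2ccc(OC)cc2)[C@H]1C(C)=C
F2 | step 9 | trimethylsilyl enol ether of 25 (C6–C7 enol ether) | C[Si](C)(C)O/C1=C\[C@@H]([Si](C)(C)Cc2ccccc2)C/C(C)=C/[C@@H](OCc2ccc(OC)cc2)C/C(C)=C\1
F3 | step 6 | trans-6-(2-hydroxypropan-2-yl)-5-[(4-methoxybenzyl)oxy]-3-methylcyclohex-2-en-1-one | O=C1C=C(C)C[C@H](OCc2ccc(OC)cc2)[C@H]1C(C)(C)O
F0 | step 10 | none | none
F4 | step 11 | (1(10)E,4Z)-8α-[benzyl(dimethyl)silyl]-6α-hydroxy-2α-[(4-methoxybenzyl)oxy]-13-norgermacra-1(10),4-dien-12-oic acid | O[C@H]1[C@H](CC(=O)O)[C@@H]([Si](C)(C)Cc2ccccc2)C/C(C)=C/[C@@H](OCc2ccc(OC)cc2)C/C(C)=C\1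
F5 | step 12 | tert-butyl ester analogue of 28 | O=C1[C@H](CC(=O)OC(C)(C)C)[C@@H]([Si](C)(C)Cc2ccccc2)C/C(C)=C/[C@@H](OCc2ccc(OC)cc2)C/C(C)=C\1
F6 | step 12 | tert-butyl ester analogue of 30 (6β-hydroxy) | O[C@@H]1[C@H](CC(=O)OC(C)(C)C)[C@@H]([Si](C)(C)Cc2ccccc2)C/C(C)=C/[C@@H](OCc2ccc(OC)cc2)C/C(C)=C\1
F7 | step 12 | 6β-methanesulfonate of F6 | CS(=O)(=O)O[C@@H]1[C@H](CC(=O)OC(C)(C)C)[C@@H]([Si](C)(C)Cc2ccccc2)C/C(C)=C/[C@@H](OCc2ccc(OC)cc2)C/C(C)=C\1
A1 | alternative 1 | α-phosphono 6,12-lactone | CCOP(=O)(OCC)[C@@H]1C(=O)O[C@H]2[C@H]1[C@@H](OC(=O)/C(C)=C\C)C[C@@]1(C)O[C@@H]1[C@@H](O[Si](C)(C)C(C)(C)C)C[C@@]1(C)O[C@@H]21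
A2 | alternative 1 | C6 diazophosphonoacetate of the ten-membered diepoxide | CCOP(=O)(OCC)C(=[N+]=[N-])C(=O)O[C@H]1C[C@@H](OC(=O)/C(C)=C\C)C[C@@]2(C)O[C@@H]2[C@@H](O[Si](C)(C)C(C)(C)C)C[C@@]2(C)O[C@@H]12
A3 | alternative 2 | isoxazoline-bridged ten-membered lactone | C1C(=O)O[C@H]2[C@H]1[C@@H](O[Si](C)(C)C(C)(C)C)C/C(C)=C/C1=NO[C@](C)(C1)[C@@H]2O[Si](CC)(CC)CC
A4 | alternative 2 | open-chain aldoxime lactone | C1C(=O)O[C@H]([C@@H](O[Si](CC)(CC)CC)C(C)=C)[C@H]1[C@@H](O[Si](C)(C)C(C)(C)C)C/C(C)=C/C=NO
A5 | alternative 3 | C5 iodo 6,12-lactone with free C4 hydroxyl | O=C1C[C@@H]2[C@@H](OCc3ccc(OC)cc3)C/C(C)=C/[C@@H](O[Si](C)(C)C(C)(C)C)C[C@@](C)(O)[C@H](I)[C@H]2O1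
A6 | alternative 3 | ten-membered 4-hydroxy-5Z-ene acid | OC(=O)C[C@@H]1[C@@H](OCc2ccc(OC)cc2)C/C(C)=C/[C@@H](O[Si](C)(C)C(C)(C)C)C[C@@](C)(O)/C=C\1
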